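**Retrosynthetic overview**
1. Two Suzuki–Miyaura disconnections (C8–C9 and C8'–C9') give an epoxy-ring alkyne ester, an ε-ring alkyne ester and a central all-E C18 heptaenyl dibromide.
2. The dibromide comes from a C12 trienediyne (two carboaluminated silylbutadiynes joined through (E)-1,2-diiodoethene), capped at both ends with (E)-2-bromo-1-iodopropene.
3. Both ring esters come from one (1R,4R)-4-alkynylcyclohex-2-enol: direct acylation gives the ε ring; alkene shift into conjugation, hydroxyl-directed epoxidation and Mitsunobu inversion with hexadecanoic acid give the epoxy ring.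
4. That cyclohexenol comes from a 4-alkynylcyclohex-2-enone made by one-carbon ring expansion (siloxycyclopropane opening) of a cyclopentanone, itself from enantioselective conjugate alkynylation/methylation of 4,4-dimethylcyclopentenone. Ring order: cyclopentanone, fused cyclopropane, cyclohexenone, then the epoxide.
5. Hexadecanoic acid is assembled C7 + C6 + C3 by two copper-catalysed Grignard couplings.

Assumption: positions in the Why lines use carotenoid numbering (ring C1–C6, chain C7–C15, primes for the ε half); compound 9 is acetylene carrying a tri(propan-2-yl)silyl protecting group.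

**Route**

Step 1
Reactants: 1 1-bromoheptane; 2 1,6-dibromohexane
Product: 4 1-bromotridecane, via heptylmagnesium bromide 3 (not isolated)
Conditions: Mg, THF; then 2 (3 equiv), Li2CuCl4 (2 mol%), THF, −10 to 0 °C
Reagents that add atoms: none
Why: Copper-catalysed Grignard–alkyl bromide cross-coupling (Kochi type); the threefold excess of 2 makes monosubstitution dominant and unreacted 2 is distilled off.

Step 2
Reactants: 4 1-bromotridecane; 5 oxetan-2-one (β-propiolactone)
Product: 7 hexadecanoic acid, via tridecylmagnesium bromide 6 (not isolated)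
Conditions: Mg, THF; then 5, CuBr·SMe2 (3 mol%), THF/Me2S, −30 to 0 °C; aq. HCl
Reagents that add atoms: none
Why: Copper-catalysed Grignard opening of β-propiolactone by SN2 attack at the O–CH2 carbon (alkyl–oxygen cleavage) is a three-carbon homologation that gives the C16 acid directly.

Step 3
Reactants: 8 4,4-dimethylcyclopent-2-en-1-one; 9 ethynyltri(propan-2-yl)silane
Product: 12 (2S,3S)-2,4,4-trimethyl-3-{[tri(propan-2-yl)silyl]ethynyl}cyclopentan-1-one, via alkynylalane 10 (not isolated), via aluminium enolate 11 (not isolated)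
Conditions: 9, Me3Al, Et3N (10 mol%), toluene, 60 °C; then 8, Ni(acac)2 (5 mol%), chiral t-Bu-box (6 mol%), i-Bu2AlH (5 mol%), t-BuOMe, −20 °C; then MeLi; MeI, DMPU, −40 to 0 °C
Reagents that add atoms: iodomethane, CI
Why: Proposed new method: enantioselective nickel-catalysed conjugate alkynylation of a γ,γ-disubstituted cyclopentenone with in-flask C-methylation of the aluminium enolate; the alane activates the carbonyl while low-valent nickel bound to the C2-symmetric bis(oxazoline) adds across the enone to a nickel-allyl/aluminium enolate, and alkynyl transfer plus reductive elimination forge the C6'–C7' bond on the ligand-selected face (ligand antipode chosen to give 3S), the rod-shaped alkynyl group tolerating the adjacent quaternary carbon; MeLi turns enolate 11 into an ate complex that is methylated anti to the alkynyl group; closest known reaction type: nickel-catalysed conjugate addition of dimethylaluminium acetylides to cyclic enones (including the nickel–bis(oxazoline) enantioselective variant on cyclohexenone) and alkylation of aluminium enolates through their ate complexes.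

Step 4
Reactants: 12 (2S,3S)-2,4,4-trimethyl-3-{[tri(propan-2-yl)silyl]ethynyl}cyclopentan-1-one
Product: 13 trimethyl{[(3R)-2,4,4-trimethyl-3-{[tri(propan-2-yl)silyl]ethynyl}cyclopent-1-en-1-yl]oxy}silane
Conditions: Me3SiCl, NaI, Et3N, MeCN, 23 °C
Reagents that add atoms: chlorotrimethylsilane, C[Si](C)(C)Cl
Why: Thermodynamic enol silylation (iodotrimethylsilane made in the flask) gives the tetrasubstituted enol ether on the methyl-bearing side, which fixes where the ring will be enlarged; the C2 centre is erased and C3 is untouched.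

Step 5
Reactants: 13 trimethyl{[(3R)-2,4,4-trimethyl-3-{[tri(propan-2-yl)silyl]ethynyl}cyclopent-1-en-1-yl]oxy}silane
Product: 14 trimethyl{[(1S,4R,5S)-3,3,5-trimethyl-4-{[tri(propan-2-yl)silyl]ethynyl}bicyclo[3.1.0]hexan-1-yl]oxy}silane
Conditions: Et2Zn, CH2I2, CH2Cl2, 0 to 23 °C
Reagents that add atoms: diiodomethane, ICI
Why: Simmons–Smith (Furukawa) cyclopropanation of the electron-rich silyl enol ether, with the alkyne inert and methylene delivered anti to the alkynyl group; either cyclopropane epimer would give the same enone in step 6.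

Step 6
Reactants: 14 trimethyl{[(1S,4R,5S)-3,3,5-trimethyl-4-{[tri(propan-2-yl)silyl]ethynyl}bicyclo[3.1.0]hexan-1-yl]oxy}silane
Product: 16 (4R)-3,5,5-trimethyl-4-{[tri(propan-2-yl)silyl]ethynyl}cyclohex-2-en-1-one, via chloroketone 15 (not isolated)
Conditions: FeCl3 (2.2 equiv), DMF, 0 to 23 °C; then NaOAc, 60 °C
Reagents that add atoms: none
Why: Key ring expansion (Ito–Saegusa): one-electron oxidation by FeCl3 gives a cyclopropyloxy radical whose β-scission cleaves the internal bond to the tertiary radical, enlarging the five-membered to a six-membered ketone in a stepwise radical, non-pericyclic process; chlorine capture and acetate-mediated E1cB loss of HCl place the C4'=C5' alkene, and the untouched C6' stereocentre is retained.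

Step 7
Reactants: 16 (4R)-3,5,5-trimethyl-4-{[tri(propan-2-yl)silyl]ethynyl}cyclohex-2-en-1-one
Product: 17 (1R,4R)-3,5,5-trimethyl-4-{[tri(propan-2-yl)silyl]ethynyl}cyclohex-2-en-1-ol
Conditions: (S)-2-methyl-CBS-oxazaborolidine (20 mol%), catecholborane, toluene, −78 °C; MeOH, aq. NaOH
Reagents that add atoms: none
Why: Corey–Bakshi–Shibata reduction with the alkenyl arm as the large group gives the (1R)-allylic alcohol, trans to the alkynyl group (matched with the substrate bias from the pseudoaxial ring methyl), which sets C3'.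

Step 8
Reactants: 17 (1R,4R)-3,5,5-trimethyl-4-{[tri(propan-2-yl)silyl]ethynyl}cyclohex-2-en-1-ol
Product: 18 (1R,4S)-4-ethynyl-3,5,5-trimethylcyclohex-2-en-1-ol
Conditions: Bu4NF, THF, 0 °C
Reagents that add atoms: none
Why: Fluoride-induced cleavage of the alkynyl–silicon bond; no stereocentre is touched (the descriptor at C4 changes only through CIP priorities).

Step 9
Reactants: 18 (1R,4S)-4-ethynyl-3,5,5-trimethylcyclohex-2-en-1-ol; 7 hexadecanoic acid
Product: 19 (1R,4S)-4-ethynyl-3,5,5-trimethylcyclohex-2-en-1-yl hexadecanoate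
Conditions: DCC, DMAP (cat.), CH2Cl2, 0 to 23 °C
Reagents that add atoms: none
Why: Steglich esterification acylates the allylic alcohol with retention, completing the ε-ring building block with the (3'R,6'S) arrangement.

Step 10
Reactants: 17 (1R,4R)-3,5,5-trimethyl-4-{[tri(propan-2-yl)silyl]ethynyl}cyclohex-2-en-1-ol
Product: 21 (1S)-4-ethynyl-3,5,5-trimethylcyclohex-3-en-1-ol, via silylated enynol 20 (not isolated)
Conditions: KOt-Bu (1.5 equiv), DMSO, 40 °C; then H2O, Bu4NF, THF, 23 °C
Reagents that add atoms: none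
Why: Base-mediated prototropic shift: the C6–H is both allylic and propargylic, so equilibration through the delocalised carbanion moves the ring alkene into conjugation with the silylalkyne (tetrasubstituted enyne as thermodynamic sink, the bulky silyl cap preventing acetylide formation), in analogy to the base-induced ε- to β-end-group isomerisation of 3-hydroxy carotenoids, which leaves the carbinol centre intact; fluoride then frees the alkyne.

Step 11
Reactants: 21 (1S)-4-ethynyl-3,5,5-trimethylcyclohex-3-en-1-ol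
Product: 22 (1R,3R,6R)-6-ethynyl-1,5,5-trimethyl-7-oxabicyclo[4.1.0]heptan-3-ol
Conditions: VO(acac)2 (5 mol%), t-BuOOH, CH2Cl2, 0 to 23 °C
Reagents that add atoms: tert-butyl hydroperoxide, CC(C)(C)OO
Why: Hydroxyl-directed vanadium-catalysed epoxidation of the homoallylic alcohol delivers oxygen syn to the OH group, setting C5 and C6 of the epoxy ring.

Step 12
Reactants: 22 (1R,3R,6R)-6-ethynyl-1,5,5-trimethyl-7-oxabicyclo[4.1.0]heptan-3-ol; 7 hexadecanoic acid
Product: 23 (1R,3S,6R)-6-ethynyl-1,5,5-trimethyl-7-oxabicyclo[4.1.0]heptan-3-yl hexadecanoate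
Conditions: PPh3, DIAD, toluene, 0 to 23 °C
Reagents that add atoms: none
Why: Mitsunobu esterification proceeds with SN2 inversion at the carbinol carbon, so the hexadecanoate ends up anti to the epoxide, (3S,5R,6R) in carotenoid numbering; the epoxide is inert to the neutral conditions.

Step 13
Reactants: 24 (Z)-1-methoxybut-1-en-3-yne
Product: 26 buta-1,3-diyn-1-yl(trimethyl)silane, via lithium butadiynide 25 (not isolated)
Conditions: LiN(i-Pr)2 (2 equiv), THF, −78 to −30 °C; then Me3SiCl (1 equiv)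
Reagents that add atoms: chlorotrimethylsilane, C[Si](C)(C)Cl
Why: Deprotonation and β-elimination of methanol from the methoxyenyne give lithium butadiynide, which is silylated once at the metalated terminus (Zweifel-type butadiyne synthesis).

Step 14
Reactants: 26 buta-1,3-diyn-1-yl(trimethyl)silane; 27 (E)-1,2-diiodoethene
Product: 30 (3E,5E,7E)-3,8-dimethyldeca-3,5,7-triene-1,9-diyne, via alkenylalane 28 (not isolated), via bis(trimethylsilyl) trienediyne 29 (not isolated)
Conditions: 26 (2 equiv), Me3Al (2 equiv), Cp2ZrCl2 (20 mol%), ClCH2CH2Cl, 23 °C; then 27 (1 equiv, 0.5 equiv per alane), Pd(PPh3)4 (5 mol%), ZnCl2 (cocatalyst), THF, 23 °C; then MeOH, K2CO3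
Reagents that add atoms: trimethylaluminium, C[Al](C)C; buta-1,3-diyn-1-yl(trimethyl)silane (second equivalent of 26), C[Si](C)(C)C#CC#C
Why: Negishi zirconium-catalysed syn-carboalumination places methyl on the internal and aluminium on the terminal alkyne carbon (E-alkenylalane); two molecules of alane 28 then couple with the two C–I bonds of 27 under palladium catalysis with retention to give the all-E triene, and methanolic K2CO3 cleaves both C–Si bonds.

Step 15
Reactants: 31 propyne
Product: 32 (E)-2-bromo-1-iodoprop-1-ene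
Conditions: IBr, CH2Cl2, −78 °C
Reagents that add atoms: iodine monobromide, IBr
Why: Anti addition of IBr through an iodonium ion, with bromide opening at the more substituted carbon, gives the E alkene with two halogens of different reactivity.

Step 16
Reactants: 30 (3E,5E,7E)-3,8-dimethyldeca-3,5,7-triene-1,9-diyne; 32 (E)-2-bromo-1-iodoprop-1-ene
Product: 34 (2E,4E,6E,8E,10E,12E,14E)-2,15-dibromo-6,11-dimethylhexadeca-2,4,6,8,10,12,14-heptaene, via bis(alkenylzirconocene) 33 (not isolated)
Conditions: Cp2Zr(H)Cl (2.2 equiv), THF, 23 °C; then 32 (2.2 equiv in all, one per terminus), Pd(PPh3)4 (5 mol%), ZnCl2 (20 mol%), 0 to 23 °C, dark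
Reagents that add atoms: (E)-2-bromo-1-iodoprop-1-ene (second equivalent of 32), I/C=C(C)/Br
Why: Twofold syn hydrozirconation puts zirconium on both terminal carbons (E), and the zinc-assisted palladium-catalysed Negishi coupling joins each terminus to one molecule of 32, only at its C–I bond and with retention, so the C12 diyne gains two C3 units and the two C(Me)–Br termini remain for steps 17 and 18.

Step 17
Reactants: 19 (1R,4S)-4-ethynyl-3,5,5-trimethylcyclohex-2-en-1-yl hexadecanoate; 34 (2E,4E,6E,8E,10E,12E,14E)-2,15-dibromo-6,11-dimethylhexadeca-2,4,6,8,10,12,14-heptaene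
Product: 36 (1R,4R)-4-[(1E,3E,5E,7E,9E,11E,13E,15E)-16-bromo-3,7,12-trimethylheptadeca-1,3,5,7,9,11,13,15-octaen-1-yl]-3,5,5-trimethylcyclohex-2-en-1-yl hexadecanoate, via alkenylboronate 35 (not isolated)
Conditions: pinacolborane, Cp2Zr(H)Cl (10 mol%), Et3N (10 mol%), CH2Cl2, 40 °C; then 34 (3 equiv), Pd(OAc)2 (5 mol%), SPhos (10 mol%), aq. K3PO4, THF, 40 °C, dark
Reagents that add atoms: none
Why: Zirconium-catalysed syn hydroboration gives the (E)-alkenylboronate, and Suzuki–Miyaura coupling with excess 34 forms the C8'–C9' bond at one terminus with retention of both alkene geometries; the trans-disposed side chain shields the hindered allylic ester from ionisation by zerovalent palladium, and unreacted 34 is recovered.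

Step 18
Reactants: 23 (1R,3S,6R)-6-ethynyl-1,5,5-trimethyl-7-oxabicyclo[4.1.0]heptan-3-yl hexadecanoate; 36 (1R,4R)-4-[(1E,3E,5E,7E,9E,11E,13E,15E)-16-bromo-3,7,12-trimethylheptadeca-1,3,5,7,9,11,13,15-octaen-1-yl]-3,5,5-trimethylcyclohex-2-en-1-yl hexadecanoate
Product: 38 (3S,5R,6S,3'R,6'R)-5,6-epoxy-5,6-dihydro-β,ε-carotene-3,3'-diyl dihexadecanoate, via alkenylboronate 37 (not isolated)
Conditions: pinacolborane, Cp2Zr(H)Cl (10 mol%), Et3N (10 mol%), CH2Cl2, 40 °C; then 36, Pd(OAc)2 (5 mol%), SPhos (10 mol%), aq. K3PO4, THF, 40 °C, dark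
Reagents that add atoms: none
Why: The same hydroboration/Suzuki–Miyaura sequence forms C8–C9 with retention; the tetrasubstituted vinyl epoxide and both esters tolerate the mild, weakly basic conditions, and all five stereocentres are already in place.

**Compound list**
1 | 1-bromoheptane | CCCCCCCBr | starting material
2 | 1,6-dibromohexane | BrCCCCCCBr | starting material
3 | heptylmagnesium bromide | CCCCCCC[Mg]Br | intermediate
4 | 1-bromotridecane | CCCCCCCCCCCCCBr | intermediate
5 | oxetan-2-one (β-propiolactone) | O=C1CCO1 | starting material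
6 | tridecylmagnesium bromide | CCCCCCCCCCCCC[Mg]Br | intermediate
7 | hexadecanoic acid | CCCCCCCCCCCCCCCC(=O)O | intermediate
8 | 4,4-dimethylcyclopent-2-en-1-one | CC1(C)CC(=O)C=C1 | starting material
9 | ethynyltri(propan-2-yl)silane | C#C[Si](C(C)C)(C(C)C)C(C)C | starting material
10 | dimethyl{[tri(propan-2-yl)silyl]ethynyl}alumane | C[Al](C)C#C[Si](C(C)C)(C(C)C)C(C)C | intermediate
11 | dimethylaluminium (3S)-4,4-dimethyl-3-{[tri(propan-2-yl)silyl]ethynyl}cyclopent-1-en-1-olate | CC(C)[Si](C(C)C)(C(C)C)C#C[C@H]1C=C(O[Al](C)C)CC1(C)C | intermediate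
12 | (2S,3S)-2,4,4-trimethyl-3-{[tri(propan-2-yl)silyl]ethynyl}cyclopentan-1-one | CC(C)[Si](C(C)C)(C(C)C)C#C[C@H]1[C@H](C)C(=O)CC1(C)C | intermediate
13 | trimethyl{[(3R)-2,4,4-trimethyl-3-{[tri(propan-2-yl)silyl]ethynyl}cyclopent-1-en-1-yl]oxy}silane | CC(C)[Si](C(C)C)(C(C)C)C#C[C@H]1C(C)=C(O[Si](C)(C)C)CC1(C)C | intermediate
14 | trimethyl{[(1S,4R,5S)-3,3,5-trimethyl-4-{[tri(propan-2-yl)silyl]ethynyl}bicyclo[3.1.0]hexan-1-yl]oxy}silane (CH2 anti to the alkynyl group) | CC(C)[Si](C(C)C)(C(C)C)C#C[C@H]1[C@]2(C)C[C@]2(O[Si](C)(C)C)CC1(C)C | intermediate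
15 | (4S)-3-chloro-3,5,5-trimethyl-4-{[tri(propan-2-yl)silyl]ethynyl}cyclohexan-1-one (both C3 epimers) | CC(C)[Si](C(C)C)(C(C)C)C#C[C@H]1C(C)(Cl)CC(=O)CC1(C)C | intermediate
16 | (4R)-3,5,5-trimethyl-4-{[tri(propan-2-yl)silyl]ethynyl}cyclohex-2-en-1-one | CC(C)[Si](C(C)C)(C(C)C)C#C[C@H]1C(C)=CC(=O)CC1(C)C | intermediate
17 | (1R,4R)-3,5,5-trimethyl-4-{[tri(propan-2-yl)silyl]ethynyl}cyclohex-2-en-1-ol | CC(C)[Si](C(C)C)(C(C)C)C#C[C@H]1C(C)=C[C@H](O)CC1(C)C | intermediate
18 | (1R,4S)-4-ethynyl-3,5,5-trimethylcyclohex-2-en-1-ol | C#C[C@H]1C(C)=C[C@H](O)CC1(C)C | intermediate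
19 | (1R,4S)-4-ethynyl-3,5,5-trimethylcyclohex-2-en-1-yl hexadecanoate | C#C[C@H]1C(C)=C[C@H](OC(=O)CCCCCCCCCCCCCCC)CC1(C)C | intermediate
20 | (1S)-3,5,5-trimethyl-4-{[tri(propan-2-yl)silyl]ethynyl}cyclohex-3-en-1-ol | CC(C)[Si](C(C)C)(C(C)C)C#CC1=C(C)C[C@H](O)CC1(C)C | intermediate
21 | (1S)-4-ethynyl-3,5,5-trimethylcyclohex-3-en-1-ol | C#CC1=C(C)C[C@H](O)CC1(C)C | intermediate
22 | (1R,3R,6R)-6-ethynyl-1,5,5-trimethyl-7-oxabicyclo[4.1.0]heptan-3-ol (epoxide syn to OH) | O[C@@H]1CC(C)(C)[C@]2(C#C)O[C@]2(C)C1 | intermediate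
23 | (1R,3S,6R)-6-ethynyl-1,5,5-trimethyl-7-oxabicyclo[4.1.0]heptan-3-yl hexadecanoate (epoxide anti to ester) | CCCCCCCCCCCCCCCC(=O)O[C@H]1CC(C)(C)[C@]2(C#C)O[C@]2(C)C1 | intermediate
24 | (Z)-1-methoxybut-1-en-3-yne | CO/C=C\C#C | starting material
25 | lithium buta-1,3-diyn-1-ide | [Li]C#CC#C | intermediate
26 | buta-1,3-diyn-1-yl(trimethyl)silane | C[Si](C)(C)C#CC#C | intermediate
27 | (E)-1,2-diiodoethene | I/C=C/I | starting material
28 | dimethyl[(1E)-2-methyl-4-(trimethylsilyl)but-1-en-3-yn-1-yl]alumane | C[Al](C)/C=C(\C)C#C[Si](C)(C)C | intermediate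
29 | [(3E,5E,7E)-3,8-dimethyldeca-3,5,7-triene-1,9-diyne-1,10-diyl]bis(trimethylsilane) | C[Si](C)(C)C#C/C(C)=C/C=C/C=C(C)/C#C[Si](C)(C)C | intermediate
30 | (3E,5E,7E)-3,8-dimethyldeca-3,5,7-triene-1,9-diyne | C#C/C(C)=C/C=C/C=C(C)/C#C | intermediate
31 | propyne | CC#C | starting material
32 | (E)-2-bromo-1-iodoprop-1-ene | I/C=C(C)/Br | intermediate
33 | [(1E,3E,5E,7E,9E)-3,8-dimethyldeca-1,3,5,7,9-pentaene-1,10-diyl]bis[chloridobis(cyclopentadienyl)zirconium] | Cl[Zr](C1C=CC=C1)(C1C=CC=C1)/C=C/C(C)=C/C=C/C=C(C)/C=C/[Zr](Cl)(C1C=CC=C1)C1C=CC=C1 | intermediate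
34 | (2E,4E,6E,8E,10E,12E,14E)-2,15-dibromo-6,11-dimethylhexadeca-2,4,6,8,10,12,14-heptaene | Br/C(C)=C/C=C/C(C)=C/C=C/C=C(C)/C=C/C=C(C)/Br | intermediate
35 | (1R,4R)-3,5,5-trimethyl-4-[(E)-2-(4,4,5,5-tetramethyl-1,3,2-dioxaborolan-2-yl)ethenyl]cyclohex-2-en-1-yl hexadecanoate | CC1(C)OB(/C=C/[C@H]2C(C)=C[C@H](OC(=O)CCCCCCCCCCCCCCC)CC2(C)C)OC1(C)C | intermediate
36 | (1R,4R)-4-[(1E,3E,5E,7E,9E,11E,13E,15E)-16-bromo-3,7,12-trimethylheptadeca-1,3,5,7,9,11,13,15-octaen-1-yl]-3,5,5-trimethylcyclohex-2-en-1-yl hexadecanoate | Br/C(C)=C/C=C/C(C)=C/C=C/C=C(C)/C=C/C=C(C)/C=C/[C@H]1C(C)=C[C@H](OC(=O)CCCCCCCCCCCCCCC)CC1(C)C | intermediate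
37 | (1R,3S,6S)-1,5,5-trimethyl-6-[(E)-2-(4,4,5,5-tetramethyl-1,3,2-dioxaborolan-2-yl)ethenyl]-7-oxabicyclo[4.1.0]heptan-3-yl hexadecanoate | CCCCCCCCCCCCCCCC(=O)O[C@H]1CC(C)(C)[C@]2(/C=C/B3OC(C)(C)C(C)(C)O3)O[C@]2(C)C1 | intermediate
38 | (3S,5R,6S,3'R,6'R)-5,6-epoxy-5,6-dihydro-β,ε-carotene-3,3'-diyl dihexadecanoate (lutein 5,6-epoxide dipalmitate) | CCCCCCCCCCCCCCCC(=O)O[C@H]1CC(C)(C)[C@]2(/C=C/C(C)=C/C=C/C(C)=C/C=C/C=C(C)/C=C/C=C(C)/C=C/[C@H]3C(C)=C[C@H](OC(=O)CCCCCCCCCCCCCCC)CC3(C)C)O[C@]2(C)C1 | target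

**Totals**
Total step count: 18.
Longest linear sequence: 9 steps (steps 3, 4, 5, 6, 7, 10, 11, 12 and 18, from 8 to 38; the ε branch through steps 8, 9 and 17 is equally long).

**Three steps most likely to fail**

Step 3 (the proposed new method). The β-carbon is neopentyl-like and neither the enantioselectivity nor the methyl trapping has precedent on this substrate. The fallback uses known chemistry, sets out from 8 and 9 and comes back to the route at 17. Alane 10 is made as in step 3 and added to 8 with ligand-free Ni(acac)2/i-Bu2AlH (the established racemic nickel-catalysed alkynylalane conjugate addition), which gives the racemic aluminium enolate F1. MeLi and MeI convert it into the racemic trans ketone F2. Steps 4 to 6 carried out unchanged give the racemic silyl enol ether F3, the racemic siloxycyclopropane F4, the racemic chloroketone F5 (not isolated) and the racemic enone F6. The stereocentres are then set by the reagent alone: the (S)-CBS reduction of step 7 turns the (4R)-half of F6 into 17 and the (4S)-half into the cis alcohol F7. These two are diastereomers and are separated by chromatography. F7 is not lost, because step 10 erases the C4 centre and converts it into 21 as well.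

Step 10 (alkene shift). The silyl group may be lost before the shift, which would stall the reaction at the acetylide, and allene isomers may form. The fallback sets out from 16 and comes back at 20. At the ketone stage the C4 proton is vinylogously acidic, so catalytic KOt-Bu in t-BuOH deconjugates 16 to the β,γ-unsaturated ketone F8 (the known 3-oxo-α to 3-oxo-β end-group isomerisation). NaBH4 gives the racemic alcohol F9. Lipase-catalysed kinetic resolution (Burkholderia cepacia lipase, vinyl acetate) acetylates the (1R)-enantiomer to the acetate F10 and leaves the (1S)-alcohol 20, which is desilylated with Bu4NF as in the second stage of step 10. The price is a 50% ceiling on yield.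

Step 12 (Mitsunobu inversion). The carbinol is flanked by a CH2–CMe2 unit, so SN2 attack is hindered and elimination can compete.

**Further compounds**
F1 | step 3 | racemic dimethylaluminium 4,4-dimethyl-3-{[tri(propan-2-yl)silyl]ethynyl}cyclopent-1-en-1-olate | CC(C)[Si](C(C)C)(C(C)C)C#CC1C=C(O[Al](C)C)CC1(C)C
F2 | step 3 | racemic trans-2,4,4-trimethyl-3-{[tri(propan-2-yl)silyl]ethynyl}cyclopentan-1-one | CC(C)[Si](C(C)C)(C(C)C)C#CC1C(C)C(=O)CC1(C)C
F3 | step 3 | racemic trimethyl{[2,4,4-trimethyl-3-{[tri(propan-2-yl)silyl]ethynyl}cyclopent-1-en-1-yl]oxy}silane | CC(C)[Si](C(C)C)(C(C)C)C#CC1C(C)=C(O[Si](C)(C)C)CC1(C)C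
F4 | step 3 | racemic trimethyl{[3,3,5-trimethyl-4-{[tri(propan-2-yl)silyl]ethynyl}bicyclo[3.1.0]hexan-1-yl]oxy}silane | CC(C)[Si](C(C)C)(C(C)C)C#CC1C2(C)CC2(O[Si](C)(C)C)CC1(C)C
F5 | step 3 | racemic 3-chloro-3,5,5-trimethyl-4-{[tri(propan-2-yl)silyl]ethynyl}cyclohexan-1-one | CC(C)[Si](C(C)C)(C(C)C)C#CC1C(C)(Cl)CC(=O)CC1(C)C
F6 | step 3 | racemic 3,5,5-trimethyl-4-{[tri(propan-2-yl)silyl]ethynyl}cyclohex-2-en-1-one | CC(C)[Si](C(C)C)(C(C)C)C#CC1C(C)=CC(=O)CC1(C)C
F7 | step 3 | (1R,4S)-3,5,5-trimethyl-4-{[tri(propan-2-yl)silyl]ethynyl}cyclohex-2-en-1-ol | CC(C)[Si](C(C)C)(C(C)C)C#C[C@@H]1C(C)=C[C@H](O)CC1(C)C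
F8 | step 10 | 3,5,5-trimethyl-4-{[tri(propan-2-yl)silyl]ethynyl}cyclohex-3-en-1-one | CC(C)[Si](C(C)C)(C(C)C)C#CC1=C(C)CC(=O)CC1(C)C
F9 | step 10 | racemic 3,5,5-trimethyl-4-{[tri(propan-2-yl)silyl]ethynyl}cyclohex-3-en-1-ol | CC(C)[Si](C(C)C)(C(C)C)C#CC1=C(C)CC(O)CC1(C)C
F10 | step 10 | (1R)-3,5,5-trimethyl-4-{[tri(propan-2-yl)silyl]ethynyl}cyclohex-3-en-1-yl acetate | CC(C)[Si](C(C)C)(C(C)C)C#CC1=C(C)C[C@@H](OC(C)=O)CC1(C)C
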